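**Strategy.** The cyclohexane ring carries a cis bromohydrin, equatorial C5'–Br beside the axial tertiary C4'–OH (C1' bears the dienyl chain), which anti addition to an alkene cannot give. Everything rests on breaking the C4'–C5' ring bond: a samarium α-bromo carbenoid generated at C5' from a geminal dibromide adds to the C4' methyl ketone, closing the carbocycle and setting both stereocentres in one operation. The precursor is the open-chain keto gem-dibromide 5, made by scission of the ring alkene of (S)-limonene. The isopropenyl group of the product is then borylated and joined by Suzuki coupling to a bromo-oxane vinyl iodide made from (R)-linalool.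

Key step: step 4

Remarks on the chemistry:
- Primed locants C1', C4' and C5' of the target are C4, C1 and C2 in the names of 8 and 9.
- (S)-Limonene supplies C1' and (R)-linalool supplies the oxane quaternary carbon; no bond to either centre is broken, and both configurations were checked against the target.
- Assumption: the epoxide mixture 2 is also offered commercially; if it is bought, step 1 is dropped.
- No protecting group is used.

Step 1
Reactants: 1 (S)-(−)-limonene
Product: 2 (4S)-limonene 1,2-oxide (mixture of the two C1/C2 diastereomers)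
Conditions: mCPBA (1.0 equiv), NaHCO3, CH2Cl2, 0 °C
Reagents that add atoms: m-chloroperbenzoic acid, OOC(=O)c1cccc(Cl)c1
Why: Prilezhaev epoxidation should take the electron-richer trisubstituted ring alkene in preference to the 1,1-disubstituted isopropenyl group; the lack of facial control is immaterial because C1 and C2 lose their stereochemistry in step 2, and C4 is untouched.

Step 2
Reactants: 2 (4S)-limonene 1,2-oxide
Product: 4 (S)-6-oxo-3-(prop-1-en-2-yl)heptanal, via limonene-1,2-diol 3 (not isolated)
Conditions: H5IO6 (1.2 equiv), THF/H2O, 0 °C to rt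
Reagents that add atoms: water, O
Why: Acid-promoted epoxide hydrolysis followed in the same flask by periodate (Malaprade) glycol cleavage should converge both epoxide diastereomers on one keto-aldehyde, whose single stereocentre is not enolisable and is retained.

Step 3
Reactants: 4 (S)-6-oxo-3-(prop-1-en-2-yl)heptanal
Product: 5 (S)-7,7-dibromo-5-(prop-1-en-2-yl)heptan-2-one
Conditions: P(OPh)3 (1.2 equiv), Br2 (1.1 equiv), CH2Cl2, −78 °C; then Et3N (1.2 equiv) and 4, −78 to 0 °C
Reagents that add atoms: bromine, BrBr
Why: Deoxygenative gem-dibromination of an aldehyde by the bromophosphorane pre-formed from triphenyl phosphite and bromine should be aldehyde-selective, since enolisable ketones react only on heating (to vinyl bromides) and the slight excess of phosphite leaves no free bromine for the alkene; no stereocentre is involved.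

Step 4
Reactants: 5 (S)-7,7-dibromo-5-(prop-1-en-2-yl)heptan-2-one
Product: 8 (1R,2S,4S)-2-bromo-1-methyl-4-(prop-1-en-2-yl)cyclohexan-1-ol, via α-bromoalkylsamarium carbenoid 6 (not isolated), via samarium alkoxide 7 (not isolated)
Conditions: SmI2 (2.3 equiv, 0.1 M in THF), 5 added over 30 min (final 0.02 M), 0 °C; then aq. K2CO3, 0 °C
Reagents that add atoms: none
Why: Proposed new method: two successive single-electron transfers from SmI2 to the geminal dibromide (C–Br cleavage to an α-bromoalkyl radical, then reduction to the α-bromoalkyl diiodosamarium carbenoid 6) should be followed by 6-exo-trig addition of the carbanionic carbon to the tethered methyl ketone, forming the C4'–C5' bond and closing the cyclohexane as alkoxide 7; the closest known reactions are the SmI2/dihalomethane halomethylation of ketones to halohydrins and samarium Barbier cyclisations of ω-halo ketones. The ring should close through a chair in which the existing C1' stereocentre holds its isopropenyl group equatorial. C5' is set because the configurationally labile carbenoid can adopt the arrangement with bromine equatorial (cis-1,3 to isopropenyl), and C4' because the ketone turns its methyl group equatorial and its oxygen axial towards samarium, which bridges the carbenoid carbon, bromine and the carbonyl oxygen in a four-centre transition state; together this gives the cis bromohydrin with Br equatorial and OH axial. The step needs chemoselectivity for the CHBr2 group over the ketone, the alkene and the secondary C–Br of the product, which the much easier reduction of a geminal dibromide in HMPA-free THF should secure. It also needs diastereoselectivity at two centres, which rests on the equatorial anchor at C1' and the equatorial preference of bromine and methyl. Any trans bromohydrin alkoxide can close to epoxide 2 during the basic work-up whereas the cis alkoxide cannot, so stray diastereomers are diverted to a separable compound that can re-enter at step 2.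

Step 5
Reactants: 8 (1R,2S,4S)-2-bromo-1-methyl-4-(prop-1-en-2-yl)cyclohexan-1-ol
Product: 9 (1R,2S,4S)-2-bromo-1-methyl-4-[(E)-1-(4,4,5,5-tetramethyl-1,3,2-dioxaborolan-2-yl)prop-1-en-2-yl]cyclohexan-1-ol
Conditions: B2pin2 (1.5 equiv), trans-RhCl(CO)(PPh3)2 (5 mol %), toluene/MeCN 3:1, 80 °C
Reagents that add atoms: bis(pinacolato)diboron, CC1(C)OB(OC1(C)C)B1OC(C)(C)C(C)(C)O1
Why: Rhodium-catalysed dehydrogenative borylation of a 1,1-disubstituted alkene (boryl insertion, then β-hydride elimination) is a known route to 2,2-disubstituted alkenyl boronates, and the E geometry should follow from the boryl group ending anti to the bulky cyclohexyl substituent; the tertiary alcohol, the secondary bromide and the ring stereocentres take no part.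

Step 6
Reactants: 10 (R)-(−)-linalool
Product: 11 (3S,6R)-3-bromo-6-ethenyl-2,2,6-trimethyloxane
Conditions: 2,4,4,6-tetrabromocyclohexa-2,5-dienone (1.1 equiv), CH2Cl2, 0 °C to rt; chromatography
Reagents that add atoms: 2,4,4,6-tetrabromocyclohexa-2,5-dienone, O=C1C(Br)=CC(Br)(Br)C=C1Br
Why: Bromonium-induced 6-endo (Markovnikov) bromoetherification should let the tertiary hydroxyl open the bromonium ion of the trisubstituted alkene at the dimethyl-substituted carbon by anti addition, with C6 carried over from linalool; the remote centre gives little facial bias, so 11 (Br trans to ethenyl, both equatorial) is expected in an amount comparable to its C3 epimer and must be separated.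

Step 7
Reactants: 11 (3S,6R)-3-bromo-6-ethenyl-2,2,6-trimethyloxane
Product: 13 (2R,5S)-5-bromo-2,6,6-trimethyloxane-2-carbaldehyde, via secondary ozonide 12 (not isolated)
Conditions: O3, CH2Cl2, −78 °C; then PPh3, −78 °C to rt
Reagents that add atoms: ozone, [O-][O+]=O
Why: Ozonolysis with reductive work-up (Criegee mechanism) should cleave the only alkene to a non-enolisable α-alkoxy aldehyde without touching either stereocentre or the C–Br bond.

Step 8
Reactants: 13 (2R,5S)-5-bromo-2,6,6-trimethyloxane-2-carbaldehyde
Product: 14 (3S,6R)-3-bromo-6-[(E)-2-iodoethenyl]-2,2,6-trimethyloxane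
Conditions: CrCl2 (6 equiv), CHI3 (2 equiv), THF/1,4-dioxane 1:6, 0 °C to rt
Reagents that add atoms: iodoform, IC(I)I
Why: Takai olefination (addition of the geminal dichromium species from iodoform and CrCl2 to the aldehyde, then elimination) should give the E-iodoalkene selectively with this hindered aldehyde, and divalent chromium leaves an unactivated secondary bromide alone.

Step 9
Reactants: 9 (1R,2S,4S)-2-bromo-1-methyl-4-[(E)-1-(4,4,5,5-tetramethyl-1,3,2-dioxaborolan-2-yl)prop-1-en-2-yl]cyclohexan-1-ol; 14 (3S,6R)-3-bromo-6-[(E)-2-iodoethenyl]-2,2,6-trimethyloxane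
Product: 15 (1R,2S,4S)-2-bromo-4-[(2E,4E)-5-[(2R,5S)-5-bromo-2,6,6-trimethyloxan-2-yl]penta-2,4-dien-2-yl]-1-methylcyclohexan-1-ol
Conditions: Pd(PPh3)4 (5 mol %), aq. K3PO4 (3 equiv), THF, 45 °C, degassed
Reagents that add atoms: none
Why: Suzuki–Miyaura coupling should join the two sp2 carbons with retention of both alkene geometries to give the E,E-diene; zerovalent palladium with PPh3 does not insert into unactivated secondary alkyl bromides, and the cis bromohydrin cannot close to an epoxide under the mild base.

**Compound list**

1 | (S)-(−)-limonene, (4S)-1-methyl-4-(prop-1-en-2-yl)cyclohex-1-ene | CC(=C)[C@H]1CCC(C)=CC1 | starting material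
2 | (4S)-limonene 1,2-oxide, (4S)-1-methyl-4-(prop-1-en-2-yl)-7-oxabicyclo[4.1.0]heptane, mixture of the two C1/C2 diastereomers | CC(=C)[C@H]1CCC2(C)OC2C1 | intermediate
3 | (1R,2R,4S)-1-methyl-4-(prop-1-en-2-yl)cyclohexane-1,2-diol (trans-diaxial limonene-1,2-diol, principal diastereomer) | CC(=C)[C@H]1CC[C@@](C)(O)[C@H](O)C1 | intermediate (not isolated)
4 | (S)-6-oxo-3-(prop-1-en-2-yl)heptanal | CC(=C)[C@H](CC=O)CCC(C)=O | intermediate
5 | (S)-7,7-dibromo-5-(prop-1-en-2-yl)heptan-2-one | CC(=C)[C@H](CC(Br)Br)CCC(C)=O | intermediate
6 | [(3S)-1-bromo-6-oxo-3-(prop-1-en-2-yl)heptyl]diiodosamarium (α-bromoalkylsamarium carbenoid, labile at C1) | CC(=C)[C@H](CC(Br)[Sm](I)I)CCC(C)=O | intermediate (not isolated)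
7 | diiodosamarium (1R,2S,4S)-2-bromo-1-methyl-4-(prop-1-en-2-yl)cyclohexan-1-olate | CC(=C)[C@H]1CC[C@@](C)(O[Sm](I)I)[C@@H](Br)C1 | intermediate (not isolated)
8 | (1R,2S,4S)-2-bromo-1-methyl-4-(prop-1-en-2-yl)cyclohexan-1-ol | CC(=C)[C@H]1CC[C@@](C)(O)[C@@H](Br)C1 | intermediate
9 | (1R,2S,4S)-2-bromo-1-methyl-4-[(E)-1-(4,4,5,5-tetramethyl-1,3,2-dioxaborolan-2-yl)prop-1-en-2-yl]cyclohexan-1-ol | C/C(=C\B1OC(C)(C)C(C)(C)O1)[C@H]1CC[C@@](C)(O)[C@@H](Br)C1 | intermediate
10 | (R)-(−)-linalool, (3R)-3,7-dimethylocta-1,6-dien-3-ol | C=C[C@](C)(O)CCC=C(C)C | starting material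
11 | (3S,6R)-3-bromo-6-ethenyl-2,2,6-trimethyloxane | C=C[C@@]1(C)CC[C@H](Br)C(C)(C)O1 | intermediate
12 | 3-[(2R,5S)-5-bromo-2,6,6-trimethyloxan-2-yl]-1,2,4-trioxolane (secondary ozonide, mixture at the trioxolane carbon) | C1(OCOO1)[C@@]2(C)CC[C@H](Br)C(C)(C)O2 | intermediate (not isolated)
13 | (2R,5S)-5-bromo-2,6,6-trimethyloxane-2-carbaldehyde | O=C[C@@]1(C)CC[C@H](Br)C(C)(C)O1 | intermediate
14 | (3S,6R)-3-bromo-6-[(E)-2-iodoethenyl]-2,2,6-trimethyloxane | I/C=C/[C@@]1(C)CC[C@H](Br)C(C)(C)O1 | intermediate
15 | (1R,2S,4S)-2-bromo-4-[(2E,4E)-5-[(2R,5S)-5-bromo-2,6,6-trimethyloxan-2-yl]penta-2,4-dien-2-yl]-1-methylcyclohexan-1-ol | C/C(=C\C=C\[C@@]1(C)CC[C@H](Br)C(C)(C)O1)[C@H]1CC[C@@](C)(O)[C@@H](Br)C1 | target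

**Step count and risks**

Total steps: 9. Longest linear sequence: 6 (steps 1 to 5, then step 9).

Steps most likely to fail:

1. Step 4 (proposed new method). The carbenoid may be lost before it reaches the ketone, by 1,2-hydrogen shift to a terminal alkene or by hydrogen abstraction to the monobromide. Ring closure may also go through another chair, so that trans bromohydrins and then epoxide form instead of 8. The fallback uses known chemistry (inversion at the secondary carbon of a trans diol through a cyclic sulfite); it sets out from 2 and returns at 8. Hydrolysis of 2 (dilute H2SO4, THF/H2O, 0 °C) gives the trans-diaxial diol 3, this time isolated. SOCl2 and Et3N in CH2Cl2 at 0 °C convert 3 into the trans-fused cyclic sulfite of diol 3 F1. LiBr in DMF at about 80 °C should open it by SN2 attack at the secondary carbon, with inversion, to lithium (1R,2S,4S)-2-bromo-1-methyl-4-(prop-1-en-2-yl)cyclohexyl sulfite F2, which loses SO2 on work-up with dilute HCl and gives 8. The tertiary oxygen stays tied up in the sulfite during the displacement, so it cannot close to the epoxide.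

2. Step 5. β-Hydride elimination may go towards the methyl group or the ring and give allyl boronates, E/Z control may be low, or the catalyst may be diverted by O-borylation of the tertiary alcohol. The fallback fixes the E geometry by syn carbometalation of an alkyne; it sets out from 8 and returns at 9. Ozonolysis of 8 (O3, CH2Cl2/MeOH, −78 °C; Me2S) gives 1-[(1S,3S,4R)-3-bromo-4-hydroxy-4-methylcyclohexyl]ethan-1-one F3. Me3SiCl and imidazole in DMF give the trimethylsilyl ether of F3 F4. KN(SiMe3)2 and PhNTf2 in THF at −78 °C give the terminal enol triflate of F4 F5, and LiN(i-Pr)2 in THF at −78 °C eliminates triflate to the terminal alkyne [(1R,2S,4S)-2-bromo-4-ethynyl-1-methylcyclohexyl]oxy(trimethyl)silane F6. Negishi carboalumination (Me3Al, Cp2ZrCl2, CH2Cl2) adds methyl and aluminium syn to give the E-alkenyl(dimethyl)alane F7. This is trapped in the same flask with 2-isopropoxy-4,4,5,5-tetramethyl-1,3,2-dioxaborolane as the trimethylsilyl ether of 9 F8, and K2CO3 in MeOH removes the silyl group to give 9.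

3. Step 3. Chemoselectivity may be lost: the methyl ketone may be converted into a vinyl bromide, or HBr formed adventitiously may add to the isopropenyl group. The fallback makes the gem-dibromide by oxidative halogenation of a hydrazone instead of deoxygenative halogenation; it sets out from 4 and returns at 5. N2H4·H2O (1.0 equiv, EtOH, 0 °C) should condense with the aldehyde in preference to the methyl ketone to give (5S)-7-hydrazinylidene-5-(prop-1-en-2-yl)heptan-2-one F9. CuBr2 with LiOt-Bu in THF at rt then converts the hydrazone, with loss of N2, into 5.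

**Further compounds**

F1 | step 4 | cyclic sulfite of diol 3 (trans-fused 1,3,2-dioxathiolane 2-oxide, mixture at sulfur) | CC(=C)[C@H]1CC[C@@]2(C)OS(=O)O[C@@H]2C1
F2 | step 4 | lithium (1R,2S,4S)-2-bromo-1-methyl-4-(prop-1-en-2-yl)cyclohexyl sulfite | CC(=C)[C@H]1CC[C@@](C)(OS(=O)[O-])[C@@H](Br)C1.[Li+]
F3 | step 5 | 1-[(1S,3S,4R)-3-bromo-4-hydroxy-4-methylcyclohexyl]ethan-1-one | CC(=O)[C@H]1CC[C@@](C)(O)[C@@H](Br)C1
F4 | step 5 | trimethylsilyl ether of F3 | CC(=O)[C@H]1CC[C@@](C)(O[Si](C)(C)C)[C@@H](Br)C1
F5 | step 5 | terminal enol triflate of F4 | C=C(OS(=O)(=O)C(F)(F)F)[C@H]1CC[C@@](C)(O[Si](C)(C)C)[C@@H](Br)C1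
F6 | step 5 | [(1R,2S,4S)-2-bromo-4-ethynyl-1-methylcyclohexyl]oxy(trimethyl)silane | C#C[C@H]1CC[C@@](C)(O[Si](C)(C)C)[C@@H](Br)C1
F7 | step 5 | E-alkenyl(dimethyl)alane from F6 (methyl and aluminium cis) | C/C(=C\[Al](C)C)[C@H]1CC[C@@](C)(O[Si](C)(C)C)[C@@H](Br)C1
F8 | step 5 | trimethylsilyl ether of 9 | C/C(=C\B1OC(C)(C)C(C)(C)O1)[C@H]1CC[C@@](C)(O[Si](C)(C)C)[C@@H](Br)C1
F9 | step 3 | (5S)-7-hydrazinylidene-5-(prop-1-en-2-yl)heptan-2-one | CC(=C)[C@H](C/C=N/N)CCC(C)=O
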